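**Retrosynthetic overview**
1. γ-Lactone (last ring): the acyl group passes from a chiral sultam imide to the C9′–OH. That OH is unmasked when the benzylic C7–O bond of a lariciresinol-type oxolane is hydrogenolysed. The same H2/Pd step removes a C5–Br blocking group.
2. Oxolane (first ring): C9′–OH traps the C7 quinone methide of an 8–8′ bis-quinone methide (5-exo). A dihydropyridine hydride donor reduces the second (C7′) quinone methide.
3. C8–C8′ bond and both stereocentres: Si,Si phenoxyl-radical cross-coupling of sinapyl alcohol with N-(5-bromoferuloyl)-(2S)-bornane-10,2-sultam. The guaiacyl half enters at the acid oxidation level, which fixes which carbon becomes C=O.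
4. Building blocks: sinapyl alcohol from syringaldehyde (Wittig, i-Bu2AlH). The imide comes from the sultam, bromoacetyl bromide and 5-bromovanillin (N-acylation, Wittig).
5. Ring order: oxolane formed (step 5), then opened and replaced by the γ-lactone (step 6).

Assumption: the uncatalysed Cα topicity known for N-enoyl bornane-10,2-sultams ((2S)-sultam → attack on the Cα-Si face) is taken to hold for the phenoxyl-radical coupling; lignan numbering is used (C7–C9 guaiacyl unit, C7′–C9′ syringyl unit).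

**Step 1**
Reactants: 1 syringaldehyde
Product: 2 ethyl (E)-sinapate
Conditions: Ph3P=CHCO2Et (1.1 equiv), toluene, 90 °C, 4 h
Reagents that add atoms: ethyl (triphenylphosphoranylidene)acetate, CCOC(=O)C=P(c1ccccc1)(c1ccccc1)c1ccccc1
Why: Wittig olefination with a neutral ester-stabilised ylide tolerates the free phenol and gives the (E)-cinnamate, and no stereocentre is formed.

**Step 2**
Reactants: 2 ethyl (E)-sinapate
Product: 3 sinapyl alcohol
Conditions: i-Bu2AlH (4 equiv), toluene, 0 °C, 1 h; aq. potassium sodium tartrate work-up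
Reagents that add atoms: none
Why: 1,2-reduction of the α,β-unsaturated ester by i-Bu2AlH (one equivalent is spent on the phenol) stops at the allylic alcohol without touching the C=C bond, and no stereocentre is formed.

**Step 3**
Reactants: 4 (2S)-bornane-10,2-sultam
Product: 6 N-(bromoacetyl)-(2S)-bornane-10,2-sultam, via sodium sulfonamide 5 (not isolated)
Conditions: NaH (1.1 equiv), THF, 0 °C; BrCH2COBr (1.1 equiv), −78 → 0 °C
Reagents that add atoms: bromoacetyl bromide, BrCC(=O)Br
Why: N-acylation of the sulfonamide anion works because the acyl bromide reacts far faster than the primary alkyl bromide, and the three sultam stereocentres are untouched.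

**Step 4**
Reactants: 6 N-(bromoacetyl)-(2S)-bornane-10,2-sultam; 7 5-bromovanillin
Product: 10 N-[(E)-3-(3-bromo-4-hydroxy-5-methoxyphenyl)prop-2-enoyl]-(2S)-bornane-10,2-sultam, via phosphonium bromide 8 (not isolated), via acyl ylide 9 (not isolated)
Conditions: PPh3 (1.05 equiv), toluene, 60 °C; CH2Cl2 / cold 1 M NaOH, 5 min, separate, dry; 7 (1.0 equiv), toluene, 80 °C, 12 h
Reagents that add atoms: none
Why: quaternisation, deprotonation and Wittig olefination with an imide-stabilised neutral ylide give the (E)-enoyl sultam without phenol protection, and no stereocentre is formed.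

**Step 5**
Reactants: 10 N-[(E)-3-(3-bromo-4-hydroxy-5-methoxyphenyl)prop-2-enoyl]-(2S)-bornane-10,2-sultam; 3 sinapyl alcohol
Product: 15 N-{[(2S,3S,4R)-2-(3-bromo-4-hydroxy-5-methoxyphenyl)-4-(4-hydroxy-3,5-dimethoxybenzyl)oxolan-3-yl]carbonyl}-(2S)-bornane-10,2-sultam, via bromoferuloyl phenoxyl radical 11 (not isolated), via sinapyl phenoxyl radical 12 (not isolated), via bis-quinone methide 13 (not isolated), via oxolane quinone methide 14 (not isolated)
Conditions: 10 (2.0 equiv, excess recovered), Ag2O (1.1 equiv), 4 Å MS, CH2Cl2–acetone 4:1, −20 °C, 3 (1.0 equiv) added over 6 h; filter through Celite into Hantzsch ester (1.5 equiv), (PhO)2P(O)OH (5 mol %), 0 °C, 30 min; chromatography, recrystallisation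
Reagents that add atoms: none
Why: Proposed new method: Ag2O takes one electron and one proton from each phenol, and the slowly fed, more easily oxidised 3 meets an excess of radical 11 whose C5 is blocked by Br, so C8–C8′ cross-coupling (phenoxyl radical–radical coupling, the reaction type of resinol formation) is the main open channel; the sultam in its anti/s-cis conformation screens the C8-Re face with its pseudo-axial S=O, so 12 bonds to the C8-Si face, the stacked like (Si,Si) transition state common to monolignol 8–8′ couplings sets C8′, the C9′–OH closes the oxolane by 5-exo oxa-1,6-addition to the more electrophilic C7 quinone methide with the aryl group trans to the acyl group, and the surviving syringyl quinone methide is reduced by acid-catalysed hydride transfer from the Hantzsch ester; the closest known reaction types are the Ag2O-mediated sultam-controlled 8–5′ dehydrodimerisation of N-feruloyl sultams, the 8–β′ cross-coupling of ferulates with monolignols, the 8–8′ dimerisation of 5-bromoconiferyl alcohol and the Hantzsch-ester 1,6-reduction of p-quinone methides.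

**Step 6**
Reactants: 15 N-{[(2S,3S,4R)-2-(3-bromo-4-hydroxy-5-methoxyphenyl)-4-(4-hydroxy-3,5-dimethoxybenzyl)oxolan-3-yl]carbonyl}-(2S)-bornane-10,2-sultam
Product: 18 (3R,4R)-4-(4-hydroxy-3,5-dimethoxybenzyl)-3-(4-hydroxy-3-methoxybenzyl)oxolan-2-one, via debrominated oxolane imide 16 (not isolated), via hydroxy imide 17 (not isolated)
Conditions: H2 (5 bar), 20% Pd(OH)2/C, NaOAc (1.5 equiv), EtOAc–AcOH 4:1, 45 °C, 24 h; filter; DMAP (0.2 equiv), CH2Cl2, rt, 2 h
Reagents that add atoms: none
Why: heterogeneous Pd hydrogenolysis cleaves Ar–Br first and then the p-hydroxybenzylic C7–O bond (benzylic ether hydrogenolysis, as in resinol to seco-lignan reductions), after which the freed C9′–OH attacks the activated N-acyl sultam in a 5-exo-trig lactonisation that expels 4; no new stereocentre is made, C7 becomes CH2, and C8 and C8′ keep their configuration, the trans-lactone also being the thermodynamic epimer.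

**Compound list**
1 | syringaldehyde (4-hydroxy-3,5-dimethoxybenzaldehyde) | COc1cc(C=O)cc(OC)c1O | starting material
2 | ethyl (E)-sinapate | CCOC(=O)/C=C/c1cc(OC)c(O)c(OC)c1 | intermediate
3 | sinapyl alcohol, (E)-4-(3-hydroxyprop-1-enyl)-2,6-dimethoxyphenol | OC/C=C/c1cc(OC)c(O)c(OC)c1 | intermediate
4 | (2S)-bornane-10,2-sultam, (1R)-(+)-2,10-camphorsultam, (3aR,6S,7aS) | CC1(C)[C@H]2CC[C@@]13CS(=O)(=O)N[C@H]3C2 | starting material
5 | sodium salt of 4 | CC1(C)[C@H]2CC[C@@]13CS(=O)(=O)[N-][C@H]3C2.[Na+] | intermediate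
6 | N-(bromoacetyl)-(2S)-bornane-10,2-sultam | CC1(C)[C@H]2CC[C@@]13CS(=O)(=O)N(C(=O)CBr)[C@H]3C2 | intermediate
7 | 5-bromovanillin (3-bromo-4-hydroxy-5-methoxybenzaldehyde) | COc1cc(C=O)cc(Br)c1O | starting material
8 | [2-oxo-2-(sultam-N-yl)ethyl]triphenylphosphonium bromide | CC1(C)[C@H]2CC[C@@]13CS(=O)(=O)N(C(=O)C[P+](c4ccccc4)(c4ccccc4)c4ccccc4)[C@H]3C2.[Br-] | intermediate
9 | N-[(triphenylphosphoranylidene)acetyl]-(2S)-bornane-10,2-sultam | CC1(C)[C@H]2CC[C@@]13CS(=O)(=O)N(C(=O)C=P(c4ccccc4)(c4ccccc4)c4ccccc4)[C@H]3C2 | intermediate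
10 | N-[(E)-5-bromoferuloyl]-(2S)-bornane-10,2-sultam | CC1(C)[C@H]2CC[C@@]13CS(=O)(=O)N(C(=O)/C=C/c4cc(OC)c(O)c(Br)c4)[C@H]3C2 | intermediate
11 | phenoxyl radical of 10 | CC1(C)[C@H]2CC[C@@]13CS(=O)(=O)N(C(=O)/C=C/c4cc(OC)c([O])c(Br)c4)[C@H]3C2 | intermediate
12 | phenoxyl radical of 3 | OC/C=C/c1cc(OC)c([O])c(OC)c1 | intermediate
13 | (8R,8′R)-8–8′ bis-quinone methide, exocyclic C7=C1 geometry not defined | CC1(C)[C@H]2CC[C@@]13CS(=O)(=O)N(C(=O)[C@H](C=C4C=C(OC)C(=O)C(Br)=C4)[C@H](CO)C=C4C=C(OC)C(=O)C(OC)=C4)[C@H]3C2 | intermediate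
14 | (2S,3S,4R)-oxolane carrying the C7′ syringyl quinone methide | CC1(C)[C@H]2CC[C@@]13CS(=O)(=O)N(C(=O)[C@@H]4[C@@H](c5cc(OC)c(O)c(Br)c5)OC[C@@H]4C=C4C=C(OC)C(=O)C(OC)=C4)[C@H]3C2 | intermediate
15 | (2S,3S,4R)-2-(3-bromo-4-hydroxy-5-methoxyphenyl)-4-(4-hydroxy-3,5-dimethoxybenzyl)oxolane-3-carbonyl sultam (2,3-trans, 3,4-cis; same spatial arrangement as (+)-lariciresinol) | CC1(C)[C@H]2CC[C@@]13CS(=O)(=O)N(C(=O)[C@@H]4[C@@H](c5cc(OC)c(O)c(Br)c5)OC[C@@H]4Cc4cc(OC)c(O)c(OC)c4)[C@H]3C2 | intermediate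
16 | debrominated analogue of 15, (2S,3S,4R) | CC1(C)[C@H]2CC[C@@]13CS(=O)(=O)N(C(=O)[C@@H]4[C@@H](c5ccc(O)c(OC)c5)OC[C@@H]4Cc4cc(OC)c(O)c(OC)c4)[C@H]3C2 | intermediate
17 | N-[(2R,3R)-4-hydroxy-3-(4-hydroxy-3,5-dimethoxybenzyl)-2-(4-hydroxy-3-methoxybenzyl)butanoyl]-(2S)-bornane-10,2-sultam | CC1(C)[C@H]2CC[C@@]13CS(=O)(=O)N(C(=O)[C@H](Cc4ccc(O)c(OC)c4)[C@H](CO)Cc4cc(OC)c(O)c(OC)c4)[C@H]3C2 | intermediate
18 | (3R,4R)-4-(4-hydroxy-3,5-dimethoxybenzyl)-3-(4-hydroxy-3-methoxybenzyl)oxolan-2-one | COc1cc(C[C@H]2C(=O)OC[C@@H]2Cc2cc(OC)c(O)c(OC)c2)ccc1O | target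

**Totals**
Total step count: 6.
Longest linear sequence: 4 (steps 1, 2, 5, 6 or steps 3, 4, 5, 6).

**Steps most likely to fail**

**Step 5** is the riskiest.
- Risks: 8–8′ homo-coupling of either partner, 8′–O–4 coupling and an incomplete facial bias. A realistic yield is 25–35% based on 3.
- The fallback sets out from 10 (with 3) and comes back at 15. It makes the C7–O bond first and closes C8–C8′ by a tethered 5-exo radical cyclisation instead of a radical–radical coupling.
- Br2 (CH2Cl2, −20 °C) adds across the cinnamoyl C=C of 10 to give the 7,8-dibromide F1.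
- Shaking with sat. aq. NaHCO3 removes HBr from the p-hydroxybenzylic position to give the 8-bromo quinone methide F2.
- The primary OH of 3 (3 equiv, pyridinium tosylate cat.) adds 1,6 to F2 to give the 7-O-sinapyl 8-bromo ether F3.
- (Me3Si)3SiH, Et3B/air, toluene, −20 °C then generates the C8 radical next to the sultam imide. It closes onto C8′ of the styrene, and the benzylic C7′ radical takes up hydrogen to give 15.
- The Beckwith–Houk chair predicts 7,8-trans and 8,8′-cis. The C7 epimers are diastereomers because of the sultam and are separated at the ether or at 15.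

**Step 6** is second.
- Risks: slow C7–O hydrogenolysis next to the bulky imide, or acid-induced aryltetralin formation.
- The fallback sets out from 15 and comes back at 18. It replaces C–O hydrogenolysis by elimination, alkene hydrogenation and epimerisation.
- DBU (3 equiv, MeCN, 50 °C) triggers a retro-oxa-Michael opening of the oxolane. The freed C9′ alkoxide lactonises onto the imide with loss of 4, giving the (3E,4R)-arylidene lactone F4.
- H2 (1 bar), 10% Pd/C, NaOAc, EtOAc saturates the C=C bond from the face opposite the C8′ benzyl group and removes Br, giving mainly the cis-lactone F5.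
- DBU (0.5 equiv, toluene, 60 °C) epimerises C8 to the more stable trans-lactone 18. C8′ is not touched.

**Step 4** is third.
- Risk: the acidic phenol of 7 protonates the ylide and stalls the olefination.
- The fallback sets out from 7 (with 4) and comes back at 10. It builds the cinnamic acid first and acylates the auxiliary afterwards.
- A Perkin reaction of 7 (Ac2O, NaOAc, 150 °C) gives O-acetyl-5-bromoferulic acid F6.
- SOCl2 (cat. DMF, toluene, 60 °C) gives the acid chloride F7.
- Sodium sulfonamide 5 (from 4 and NaH, THF, 0 °C) is acylated to the O-acetyl imide F8.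
- Pyrrolidine (1.2 equiv, CH2Cl2, 0 °C, 10 min) cleaves only the aryl acetate to give 10.

**Further compounds**
F1 | step 5 | N-[2,3-dibromo-3-(3-bromo-4-hydroxy-5-methoxyphenyl)propanoyl]-(2S)-bornane-10,2-sultam (C7/C8 isomer mixture) | CC1(C)[C@H]2CC[C@@]13CS(=O)(=O)N(C(=O)C(Br)C(Br)c4cc(OC)c(O)c(Br)c4)[C@H]3C2
F2 | step 5 | 8-bromo quinone methide of the sultam imide (C8 mixture) | CC1(C)[C@H]2CC[C@@]13CS(=O)(=O)N(C(=O)C(Br)C=C4C=C(OC)C(=O)C(Br)=C4)[C@H]3C2
F3 | step 5 | N-[2-bromo-3-(3-bromo-4-hydroxy-5-methoxyphenyl)-3-((E)-sinapyloxy)propanoyl]-(2S)-bornane-10,2-sultam (C7/C8 isomers, separable) | CC1(C)[C@H]2CC[C@@]13CS(=O)(=O)N(C(=O)C(Br)C(OC/C=C/c4cc(OC)c(O)c(OC)c4)c4cc(OC)c(O)c(Br)c4)[C@H]3C2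
F4 | step 6 | (3E,4R)-3-(3-bromo-4-hydroxy-5-methoxybenzylidene)-4-(4-hydroxy-3,5-dimethoxybenzyl)oxolan-2-one | O=C1OC[C@H](Cc2cc(OC)c(O)c(OC)c2)/C1=C\c1cc(OC)c(O)c(Br)c1
F5 | step 6 | (3S,4R)-4-(4-hydroxy-3,5-dimethoxybenzyl)-3-(4-hydroxy-3-methoxybenzyl)oxolan-2-one (cis) | COc1cc(C[C@@H]2C(=O)OC[C@@H]2Cc2cc(OC)c(O)c(OC)c2)ccc1O
F6 | step 4 | (E)-3-(4-acetoxy-3-bromo-5-methoxyphenyl)prop-2-enoic acid | CC(=O)Oc1c(Br)cc(/C=C/C(=O)O)cc1OC
F7 | step 4 | (E)-3-(4-acetoxy-3-bromo-5-methoxyphenyl)prop-2-enoyl chloride | CC(=O)Oc1c(Br)cc(/C=C/C(=O)Cl)cc1OC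
F8 | step 4 | N-[(E)-3-(4-acetoxy-3-bromo-5-methoxyphenyl)prop-2-enoyl]-(2S)-bornane-10,2-sultam | CC1(C)[C@H]2CC[C@@]13CS(=O)(=O)N(C(=O)/C=C/c4cc(OC)c(OC(C)=O)c(Br)c4)[C@H]3C2
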